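**Assumptions (one line each)**
- The SMILES is read as 6α‑(4‑hydroxybenzoyloxy)dauc‑8(14)‑ene‑4β,9α‑diol: trans‑fused 5/7 ring system, 1R,4R,5S,6S,9S in daucane numbering (C1 = C–CH3 ring fusion, C2/C3 = CH2CH2, C4 = C(OH)iPr, C5 = ring‑fusion CH, C6 = CH–O‑ester, C7 = CH2, C8 = C(=C14H2), C9 = CHOH, C10 = CH2). β = face of the angular methyl, α = opposite face.
- The handedness of Rh2(S‑DOSP)4 (step 5) and of IpcBH2 from (+)‑α‑pinene (step 6) is assigned from their standard empirical models and must be confirmed on the first batch. If either is reversed, the mirror‑image catalyst or reagent is used.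

## Retrosynthetic overview
1. Ferugin ⇐ late C6 esterification plus Zn opening of an 8α,9α‑epoxy‑14‑iodide, which unveils the 9α‑OH and the C8=CH2 together; the epoxide comes from a Sharpless epoxidation of a C14 allylic alcohol.
2. C4 carbinol ⇐ i‑Pr–Ce addition to a trans‑fused C4 ketone; 5α‑H/6α‑OH ⇐ reagent‑controlled syn hydroboration of a C5=C6 alkene.
3. Key step: Rh(II)‑catalysed asymmetric cyclopropanation / divinylcyclopropane (Cope) rearrangement, a formal [4+3], between an achiral 2‑methyl‑1‑vinylcyclopentene ketal and methyl vinyldiazoacetate. It forms the seven‑membered ring, the quaternary C1 stereocentre and installs C14 in one operation.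
4. Ring order: the cyclopentene is purchased; the cycloheptadiene is annulated onto it by the [4+3]. No RCM, aldol closure or hydrindanone ring expansion is used.

## Route

**Step 1**
Reactants: 1, 3‑methylcyclopent‑2‑en‑1‑one
Product: 2, 2‑bromo‑3‑methylcyclopent‑2‑en‑1‑one
Conditions: Br2, CH2Cl2, 0 °C; then Et3N, 0 °C → rt
Reagents that add atoms: bromine, BrBr
Why: Bromine addition / dehydrobromination gives the α‑bromoenone; no stereocentre.

**Step 2**
Reactants: 2
Product: 3, 6‑bromo‑7‑methyl‑1,4‑dioxaspiro[4.4]non‑6‑ene
Conditions: ethylene glycol, p‑TsOH (cat.), benzene, reflux, Dean–Stark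
Reagents that add atoms: ethylene glycol, OCCO
Why: Acid‑catalysed ketalisation masks the future C4 carbonyl as a symmetric dioxolane and makes the ring alkene electron‑neutral for the carbenoid step.

**Step 3**
Reactants: 3
Product: 4, 6‑ethenyl‑7‑methyl‑1,4‑dioxaspiro[4.4]non‑6‑ene (achiral diene)
Conditions: CH2=CHBF3K, PdCl2(dppf) (5 mol %), Cs2CO3, THF/H2O, 75 °C
Reagents that add atoms: potassium vinyltrifluoroborate, C=C[B-](F)(F)F.[K+]
Why: Suzuki–Miyaura coupling of the alkenyl bromide; the basic conditions leave the ketal intact.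

**Step 4**
Reactants: 5, methyl but‑3‑enoate
Product: 6, methyl 2‑diazobut‑3‑enoate (used at once as a cold pentane solution)
Conditions: p‑ABSA, DBU, MeCN, 0 °C
Reagents that add atoms: 4‑acetamidobenzenesulfonyl azide, CC(=O)Nc1ccc(cc1)S(=O)(=O)N=[N+]=[N-]
Why: Regitz diazo transfer to the doubly activated (allylic, α‑ester) CH2 gives the vinyldiazoacetate.

**Step 5 (key step)**
Reactants: 4 and 6
Product: 7, methyl ester of the 5/7 bicyclic diene: C1 quaternary (R, angular CH3), C4 ethylene ketal, C5=C6 and C8=C9 double bonds, CO2Me on C8, C7 and C10 = CH2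
Conditions: Rh2(S‑DOSP)4 (1 mol %), hexanes, −40 °C, slow addition of 6, → rt; then PhMe, 100 °C
Reagents that add atoms: none (N2 is lost from 6)
Why: Davies tandem asymmetric cyclopropanation / Cope rearrangement (formal [4+3]): the donor/acceptor carbenoid cyclopropanates only the terminal vinyl group to give a cis‑divinylcyclopropane, whose boat Cope transition state forms the C1–C10 bond, so C1 is set by the catalyst‑controlled cyclopropanation face (heating is needed because the ring methyl sits inside the boat).

**Step 6**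
Reactants: 7
Product: 8, 6α‑hydroxy‑5α‑H (trans‑fused) ketal ester; C8=C9–CO2Me untouched
Conditions: IpcBH2 (liberated from its TMEDA adduct, ex (+)‑α‑pinene, with BF3·OEt2), THF, −25 → 0 °C; then NaBO3·4H2O, THF/H2O, rt
Reagents that add atoms: sodium perborate (O source), [Na+].[Na+].O[B-]1(O)OO[B-](O)(O)OO1
Why: Brown asymmetric hydroboration: syn addition places H on C5 and B on the less substituted C6 from the same face (hence the cis 5‑H/6‑O relationship), the reagent selects the α‑face (anti to the angular methyl, giving trans fusion), and the deactivated enoate alkene does not react.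

**Step 7**
Reactants: 8
Product: 9, trans‑fused 6α‑hydroxy‑4‑ketone (β‑hydroxy ketone), ester retained
Conditions: PPTS (0.3 equiv), acetone/H2O 9:1, 45 °C, stopped at full conversion
Reagents that add atoms: water, O
Why: Mild acid ketal hydrolysis; conditions are kept weak and short to avoid C5 epimerisation or β‑elimination.

**Step 8**
Reactants: 9
Product: 10, 4β‑hydroxy‑4α‑isopropyl‑6α‑hydroxy ester (diol)
Conditions: i‑PrMgCl (4 equiv), anhydrous CeCl3 (4 equiv), THF, −78 → −40 °C
Reagents that add atoms: isopropylmagnesium chloride, CC(C)[Mg]Cl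
Why: Organocerium 1,2‑addition (non‑basic, ketone‑selective over the conjugated ester): the nucleophile enters from the α‑face, anti to the pseudo‑axial angular methyl and on the side of the chelating C6 alkoxide, giving the 4β‑OH.

**Step 9**
Reactants: 10
Product: 11, triol: C14 primary allylic alcohol (C8=C9), 4β‑OH, 6α‑OH
Conditions: DIBAL‑H (5 equiv), CH2Cl2, −78 °C; Rochelle salt work‑up
Reagents that add atoms: none
Why: 1,2‑Reduction of the enoate to the allylic alcohol; no stereocentre changes.

**Step 10**
Reactants: 11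
Product: 12, 8α,9α‑epoxy triol (8S,9S)
Conditions: Ti(Oi‑Pr)4 (1.1 equiv), L‑(+)‑DET (1.3 equiv), t‑BuOOH (2 equiv), 4 Å MS, CH2Cl2, −25 °C
Reagents that add atoms: tert‑butyl hydroperoxide, CC(C)(C)OO
Why: Sharpless asymmetric epoxidation of an (E)‑2,3‑disubstituted primary allylic alcohol; L‑(+)‑tartrate gives the (2S,3S)‑type epoxide, which here is the α‑epoxide and fixes C9–O as 9S under reagent control.

**Step 11**
Reactants: 12
Product: 13, 8α,9α‑epoxy‑14‑iodide diol
Conditions: PPh3, I2, imidazole, CH2Cl2, 0 °C, dark
Reagents that add atoms: iodine, II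
Why: Garegg–Samuelsson (Appel‑type) iodination, selective for the primary alcohol over the hindered secondary C6‑OH and tertiary C4‑OH.

**Step 12**
Reactants: 14, 4‑hydroxybenzoic acid
Product: 15, 4‑(tert‑butyldimethylsilyloxy)benzoic acid
Conditions: TBSCl (2.2 equiv), imidazole, DMF, rt; then K2CO3, MeOH/THF/H2O, rt; citric acid to pH 4
Reagents that add atoms: tert‑butyldimethylsilyl chloride, CC(C)(C)[Si](C)(C)Cl
Why: Bis‑silylation followed by selective cleavage of the labile silyl ester leaves the phenol protected.

**Step 13**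
Reactants: 13 and 15
Product: 16, C6 4‑(TBSO)benzoate of the epoxy iodide
Conditions: 2,4,6‑Cl3C6H2COCl, Et3N, THF, rt; then 13, DMAP, PhMe, 40 °C
Reagents that add atoms: none
Why: Yamaguchi esterification of the only acylable hydroxyl (secondary C6‑OH; C4‑OH is tertiary); the cis C6‑OH/epoxide relationship prevents transannular epoxide opening.

**Step 14**
Reactants: 16
Product: 17, O‑TBS‑ferugin (9α‑OH, C8=C14H2)
Conditions: Zn dust, AcOH (5 equiv), EtOH, 25 °C
Reagents that add atoms: none
Why: Zinc‑mediated reductive β‑elimination of the 2,3‑epoxy iodide (1,3‑transposition) gives the exocyclic methylene and the allylic alcohol; the C9–O bond is not broken, so 9S is retained.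

**Step 15**
Reactants: 17
Product: 18, ferugin
Conditions: KHF2 (2.5 equiv), MeOH, rt
Reagents that add atoms: none
Why: KHF2 cleaves the aryl silyl ether selectively, leaving the benzoate ester, the allylic alcohol and the alkene untouched.

## Compound list
1 | 3‑methylcyclopent‑2‑en‑1‑one | CC1=CC(=O)CC1 | starting material
2 | 2‑bromo‑3‑methylcyclopent‑2‑en‑1‑one | CC1=C(Br)C(=O)CC1 | intermediate
3 | 6‑bromo‑7‑methyl‑1,4‑dioxaspiro[4.4]non‑6‑ene | CC1=C(Br)C2(CC1)OCCO2 | intermediate
4 | 6‑ethenyl‑7‑methyl‑1,4‑dioxaspiro[4.4]non‑6‑ene | CC1=C(C=C)C2(CC1)OCCO2 | intermediate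
5 | methyl but‑3‑enoate | C=CCC(=O)OC | starting material
6 | methyl 2‑diazobut‑3‑enoate | C=CC(=[N+]=[N-])C(=O)OC | intermediate
7 | (1R) ketal dienoate, [4+3] adduct | COC(=O)C=1CC=C2[C@](C)(CCC23OCCO3)CC=1 | intermediate
8 | 6α‑hydroxy‑5αH ketal ester | COC(=O)C=1C[C@H](O)[C@@H]2[C@](C)(CCC23OCCO3)CC=1 | intermediate
9 | 6α‑hydroxy‑4‑oxo ester | COC(=O)C=1C[C@H](O)[C@@H]2[C@](C)(CCC2=O)CC=1 | intermediate
10 | 4β,6α‑dihydroxy‑4α‑isopropyl ester | COC(=O)C=1C[C@H](O)[C@@H]2[C@](C)(CC[C@@]2(O)C(C)C)CC=1 | intermediate
11 | dauc‑8‑ene‑4β,6α,14‑triol | OCC=1C[C@H](O)[C@@H]2[C@](C)(CC[C@@]2(O)C(C)C)CC=1 | intermediate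
12 | 8α,9α‑epoxydaucane‑4β,6α,14‑triol | OC[C@@]13C[C@H](O)[C@@H]2[C@](C)(CC[C@@]2(O)C(C)C)C[C@@H]1O3 | intermediate
13 | 8α,9α‑epoxy‑14‑iododaucane‑4β,6α‑diol | IC[C@@]13C[C@H](O)[C@@H]2[C@](C)(CC[C@@]2(O)C(C)C)C[C@@H]1O3 | intermediate
14 | 4‑hydroxybenzoic acid | OC(=O)c1ccc(O)cc1 | starting material
15 | 4‑(tert‑butyldimethylsilyloxy)benzoic acid | CC(C)(C)[Si](C)(C)Oc1ccc(cc1)C(=O)O | intermediate
16 | C6 4‑(TBSO)benzoate of 13 | IC[C@@]13C[C@H](OC(=O)c4ccc(O[Si](C)(C)C(C)(C)C)cc4)[C@@H]2[C@](C)(CC[C@@]2(O)C(C)C)C[C@@H]1O3 | intermediate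
17 | O‑TBS‑ferugin | C=C1C[C@H](OC(=O)c2ccc(O[Si](C)(C)C(C)(C)C)cc2)[C@@H]2[C@](C)(CC[C@@]2(O)C(C)C)C[C@@H]1O | intermediate
18 | ferugin | C=C1C[C@H](OC(=O)c2ccc(O)cc2)[C@@H]2[C@](C)(CC[C@@]2(O)C(C)C)C[C@@H]1O | target

## Step count
- Total steps: 15
- Longest linear sequence: 13 (steps 1–3, 5–11, 13–15); steps 4 and 12 are side branches.

## Three steps most likely to fail, with fallbacks
1. **Step 5, [4+3].** The Cope step must form a quaternary centre from a tetrasubstituted alkene with the methyl inside the boat. It may stall at the divinylcyclopropane, give low ee, or lose material to ketal ylide or C–H insertion chemistry. Fallback: abandon the cycloaddition and close the seven‑membered ring last by an intramolecular Nozaki–Hiyama–Kishi reaction (C8–C9 bond, 2‑bromoallyl unit onto a C9 aldehyde). The cyclopentane precursor would come from Cu‑catalysed asymmetric conjugate addition / aldol on 3‑methylcyclopentenone; this closure gives the C8 methylene and C9 carbinol directly.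

2. **Step 6, hydroboration face and reactivity.** The substrate's own bias is weak (angular methyl versus the folded cycloheptadiene), and the alkene is neopentyl‑like, so IpcBH2 may be slow or give poor dr. Fallback: a tethered delivery instead of an intermolecular reagent. Hydrolyse 7 to the enone, CBS‑reduce to the 4α‑allylic alcohol, attach an O–SiMe2H tether, run Pt‑catalysed intramolecular hydrosilylation (Si to C6 and H to C5 from the α‑face) and Tamao‑oxidise. The resulting diol is then differentiated and C4 oxidised back to the ketone before step 8.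

3. **Steps 7–8, the β‑hydroxy ketone and i‑Pr addition.** Ketone 9 can epimerise at C5, eliminate or undergo retro‑aldol, and a secondary nucleophile on a hindered cyclopentanone may reduce or enolise it instead of adding. Fallback: bring C4 in from the chiral pool. Make the diene from terpinen‑4‑ol (O‑silylation, ozonolysis, piperidinium acetate aldol condensation to the cyclopentene carbaldehyde, Wittig methylenation) so the C(OH)iPr centre exists before the [4+3]. The cycloaddition is then run under catalyst control with Rh2(DOSP)4 (whichever enantiomer gives the required C1 configuration), and no C4 ketone is ever generated next to C5.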